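**Assumption:** the target has no stereocentre and no configurationally stable axis, so it is achiral and "single enantiomer" means the one constitution drawn; compounds 1, 4 and 5 are taken as catalogue chemicals.

**Retrosynthetic overview**
- The target (6-OH-BDE-99) comes from its methyl ether by O-demethylation; the OMe keeps the two catechol oxygens differentiated.
- The diaryl ether C–O bond comes from metal-free O-arylation of 3,4,6-tribromo-2-methoxyphenol with a (2,4-dibromophenyl)(2,4,6-trimethoxyphenyl)iodonium salt, which leaves every C–Br bond alone.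
- The tribromoguaiacol comes from OH-directed para/ortho dibromination of 3-bromo-2-methoxyphenol; the iodonium salt comes from 2,4-dibromo-1-iodobenzene and 1,3,5-trimethoxybenzene.
- No ring is formed: both benzene rings are purchased, and there is no stereochemistry to set.

**Route**

Step 1
Reactants: 1 3-bromo-2-methoxyphenol
Product: 3 3,4,6-tribromo-2-methoxyphenol, via 3,4-dibromo-2-methoxyphenol 2 (not isolated)
Conditions: Br2 (2.05 equiv), AcOH, 15 °C → rt
Reagents that add atoms: bromine, BrBr
Why: Electrophilic aromatic bromination (SEAr) in which the free OH, the strongest donor, directs first to its para position (C4) and then to its free ortho position (C6), while the OMe squeezed between OH and Br is a weak director and the dibrominated ring is too deactivated for fast attack at C5; no stereocentre is involved.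

Step 2
Reactants: 4 2,4-dibromo-1-iodobenzene; 5 1,3,5-trimethoxybenzene
Product: 7 (2,4-dibromophenyl)(2,4,6-trimethoxyphenyl)iodonium tosylate, via Koser-type iodane 6 (not isolated)
Conditions: mCPBA (1.1 equiv), TsOH·H2O (1.05 equiv), MeCN, 77 °C, 30 min; then 5, 77 °C, 10 min; Et2O precipitation
Reagents that add atoms: p-toluenesulfonic acid (used as the monohydrate), Cc1ccc(cc1)S(=O)(=O)O
Why: One-pot oxidation of the aryl iodide to the hydroxy(tosyloxy)-λ3-iodane followed by SEAr-type ligand exchange on the very electron-rich trimethoxybenzene gives the unsymmetrical diaryliodonium salt, the oxygen delivered by mCPBA leaving as water; no stereocentre is involved.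

Step 3
Reactants: 3 3,4,6-tribromo-2-methoxyphenol; 7 (2,4-dibromophenyl)(2,4,6-trimethoxyphenyl)iodonium tosylate
Product: 9 1,2,5-tribromo-4-(2,4-dibromophenoxy)-3-methoxybenzene, via potassium phenoxide 8 (not isolated)
Conditions: t-BuOK (1.1 equiv), THF, 0 °C; then 7 (1.2 equiv), 40 °C → reflux
Reagents that add atoms: none
Why: Metal-free O-arylation of a phenoxide with a diaryl-λ3-iodane (ligand exchange at iodine, then ligand coupling), in which the electron-poor, ortho-substituted 2,4-dibromophenyl group is transferred and the trimethoxyphenyl dummy ligand leaves as its iodide, and with no Cu or Pd present the five C–Br bonds are untouched; no stereocentre is involved.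

Step 4
Reactants: 9 1,2,5-tribromo-4-(2,4-dibromophenoxy)-3-methoxybenzene
Product: 11 2,3,5-tribromo-6-(2,4-dibromophenoxy)phenol, via aryloxydibromoborane 10 (not isolated)
Conditions: BBr3 (3 equiv), CH2Cl2, −78 °C → rt; then H2O
Reagents that add atoms: none
Why: Lewis-acid-mediated aryl methyl ether cleavage, in which BBr3 complexes the methoxy oxygen and bromide removes the methyl group by SN2 attack, leaves the diaryl ether and the aryl bromides intact and gives the phenol on hydrolysis of the aryloxyborane; no stereocentre is involved.

**Compound list**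

1 | 3-bromo-2-methoxyphenol | COc1c(O)cccc1Br | starting material
2 | 3,4-dibromo-2-methoxyphenol | COc1c(O)ccc(Br)c1Br | intermediate
3 | 3,4,6-tribromo-2-methoxyphenol | COc1c(O)c(Br)cc(Br)c1Br | intermediate
4 | 2,4-dibromo-1-iodobenzene | Ic1ccc(Br)cc1Br | starting material
5 | 1,3,5-trimethoxybenzene | COc1cc(OC)cc(OC)c1 | starting material
6 | 2,4-dibromo-1-[hydroxy(tosyloxy)-λ3-iodanyl]benzene (Koser-type iodane) | Cc1ccc(cc1)S(=O)(=O)OI(O)c1ccc(Br)cc1Br | intermediate
7 | (2,4-dibromophenyl)(2,4,6-trimethoxyphenyl)iodonium tosylate | COc1cc(OC)c([I+]c2ccc(Br)cc2Br)c(OC)c1.Cc1ccc(cc1)S(=O)(=O)[O-] | intermediate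
8 | potassium 3,4,6-tribromo-2-methoxyphenolate | COc1c([O-])c(Br)cc(Br)c1Br.[K+] | intermediate
9 | 1,2,5-tribromo-4-(2,4-dibromophenoxy)-3-methoxybenzene (6-MeO-BDE-99) | COc1c(Br)c(Br)cc(Br)c1Oc1ccc(Br)cc1Br | intermediate
10 | dibromo[2,3,5-tribromo-6-(2,4-dibromophenoxy)phenoxy]borane | BrB(Br)Oc1c(Br)c(Br)cc(Br)c1Oc1ccc(Br)cc1Br | intermediate
11 | 2,3,5-tribromo-6-(2,4-dibromophenoxy)phenol (6-OH-BDE-99) | Oc1c(Br)c(Br)cc(Br)c1Oc1ccc(Br)cc1Br | target

**Totals**

Total step count: 4. Longest linear sequence: 3 steps (steps 1, 3 and 4); step 2 is a one-step convergent branch.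

**Steps most likely to fail, with fallbacks**

Step 3 (most at risk). The phenoxide is di-ortho-substituted and electron-poor, so the O-arylation may be slow. The fallback sets out from compound 3 and comes back at compound 9. It is a Chan–Lam–Evans oxidative coupling of 3 with commercial (2,4-dibromophenyl)boronic acid, using Cu(OAc)2, pyridine/Et3N and 4 Å molecular sieves in CH2Cl2 under air at room temperature. This Cu(II)/Cu(III) C–O coupling does not insert into C–Br bonds at room temperature and tolerates 2,6-dihalophenols. It makes no compound outside the list (new compounds: none F0).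

Step 2. Oxidation of the electron-poor, ortho-brominated aryl iodide 4, or isolation of salt 7, may fail. The fallback sets out from compound 3 (through its potassium salt 8) and comes back at compound 9. It builds a symmetrical salt without oxidising an aryl iodide. Iodyl sulfate, made from I2 and KIO3 in concentrated H2SO4, is condensed with commercial 1,3-dibromobenzene; SEAr occurs at C4, para to one bromine and ortho to the other. Aqueous KCl then precipitates bis(2,4-dibromophenyl)iodonium chloride F1. Heating F1 with 8 (from 3 and aqueous KOH) in water/1,4-dioxane at reflux transfers one 2,4-dibromophenyl group to oxygen and gives 9.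

Step 1. The dibromination may over-run to C5 (para to OMe) or give inseparable mixtures. The fallback sets out from compound 7 and comes back at compound 11, bypassing 3, 9 and the demethylation. All three ring-A bromines are bought in place, and the phenol oxygen is made from an aldehyde:
- Commercial 2,4,5-tribromophenol, whose only free ortho position is C6, is ortho-formylated (MgCl2, Et3N, paraformaldehyde, MeCN, reflux) to 2,3,5-tribromo-6-hydroxybenzaldehyde F2.
- F2 is deprotonated with t-BuOK in THF to potassium 3,4,6-tribromo-2-formylphenolate F3.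
- F3 is O-arylated with 7, as in step 3, to 2,3,5-tribromo-6-(2,4-dibromophenoxy)benzaldehyde F4.
- Baeyer–Villiger (Dakin-type) oxidation with mCPBA in CH2Cl2 gives 2,3,5-tribromo-6-(2,4-dibromophenoxy)phenyl formate F5; the ortho aryloxy group favours aryl migration.
- KOH in MeOH/H2O, then HCl, releases 11.

**Further compounds**

F0 | step 3 | none | none
F1 | step 2 | bis(2,4-dibromophenyl)iodonium chloride | Brc1ccc([I+]c2ccc(Br)cc2Br)c(Br)c1.[Cl-]
F2 | step 1 | 2,3,5-tribromo-6-hydroxybenzaldehyde | O=Cc1c(O)c(Br)cc(Br)c1Br
F3 | step 1 | potassium 3,4,6-tribromo-2-formylphenolate | O=Cc1c([O-])c(Br)cc(Br)c1Br.[K+]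
F4 | step 1 | 2,3,5-tribromo-6-(2,4-dibromophenoxy)benzaldehyde | O=Cc1c(Oc2ccc(Br)cc2Br)c(Br)cc(Br)c1Br
F5 | step 1 | 2,3,5-tribromo-6-(2,4-dibromophenoxy)phenyl formate | O=COc1c(Oc2ccc(Br)cc2Br)c(Br)cc(Br)c1Br
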